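The pitfall in this flask is to hold the partner against two equivalents of starting material: 3.60 mM is less than 4.00 mM, which reads as too little partner to finish the bis adduct, with tris adduct out of reach. But a mono adduct caught by the capture agent has taken one equivalent of partner and asks for no second.

| flask | starting material | partner | capture agent | remark | time |
|---|---|---|---|---|---|
| autumn | 2 mM | 3.6 mM | 0.60 mM | the very flask that is asked about, followed so far |  |
| flask | 2.0 mM | 3.60 mM | 0.600 mM |  | 5.0 h |

autumn run (percent of the starting material charged)

| time / min | starting material / % | mono adduct / % |
|---|---|---|
| 3.00 | 9.1 | 14.8 |
| 5.00 | 5.8 | 9.3 |
| 8.00 | 3.6 | 7.5 |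
| 12.0 | 1.4 | 4.9 |
| 20.0 | 0.8 | 4.0 |
| 40.0 | 0 | 3.8 |

(each reading ± 1 percentage point)

- bis adduct is meant together with its crystals
- solid, in amounts per volume of the solution: crystals
- the earlier runs were read with a standard deviation of 1 percentage point
- on the list of suspects stand: starting material + partner -> mono adduct; partner + mono adduct -> bis adduct; partner + bis adduct -> tris adduct; bis adduct -> over-reaction product; crystals <-> bis adduct; mono adduct + capture agent -> trapped intermediate

- amount of starting material at 5.0 h, in percent of the starting material charged
- amount of mono adduct at 5.0 h, in percent of the starting material charged
- amount of bis adduct at 5.0 h, in percent of the starting material charged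
- amount of tris adduct at 5.0 h, in percent of the starting material charged

So I reckon with the spare partner: the partner charged, minus one equivalent per starting material, minus one more per starting material not caught, as a share of the starting material charged. The need is 3.40 mM, less than the charge, so the spare partner of this flask is 10.0 %. In the autumn readings mono adduct stands at 4.0 % and then 3.8 %, so I assume that partner and capture agent both end used up. Counting the partner then gives a rule: tris adduct equals spare partner plus mono adduct, plus two points for each point of starting material left.

The neighbouring flask, with 3.4 mM of starting material and its other charges as in this flask, needs 6.20 mM, more than its 3.60 mM of partner. Its spare partner is −76.5 %, which makes partner the limiting reagent there, so I expect that neighbour to stop with starting material or mono adduct standing, while this flask passes its spare on to tris adduct.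

For this flask I take the last readings, 0 % of starting material and 3.8 % of mono adduct, and reckon 13.8 % of tris adduct and 52.4 % of bis adduct. A mono reading off by 1 percentage point moves that bis adduct by 2 points.

The forecast says 0.2 %, 3.5 %, 47 % and 13 %, with bis adduct below mine, and holds that “little can change, since the reagents are gone”.

The flask gives 0.481 % of starting material, 1.97 % of mono adduct, 54.3 % of bis adduct and 12.9 % of tris adduct. Counted inside that bis adduct are crystals amounting to 52.6 % of the starting material charged, and half of their growth up to the asked time is done by 1.25 min.

    starting material + partner → mono adduct (k = 9.50 /M/s)
    partner + mono adduct → bis adduct (k = 8.40 /M/s)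
    partner + bis adduct → tris adduct (k = 11.0 /M/s)
    bis adduct → over-reaction product (k = 1.20 × 10⁻⁵ /s)
    crystals ⇌ bis adduct, rate k5*(cs5 - [bis adduct]) while solid is left; crystals form when [bis adduct] > cs5 (solubility = 0.0330 mM, k = 0.260 /s)
    mono adduct + capture agent → trapped intermediate (k = 22.0 /M/s)

In the neighbouring flask partner and capture agent stand at 0 % and 0 %, so the rule applies there: its spare partner of −76.5 %, with 26.9 % of mono adduct and 26.1 % of starting material left, gives 2.60 % of tris adduct, and that neighbour holds 2.62 %.

Readings and results stem from a simulated flask from invented constants, and the scatter is random.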